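**Retrosynthetic overview**
1. Target 20 is the mono-methyl ester of a meso cis-cyclobutane-1,2-dicarboxylic acid, so it comes from meso anhydride 19 by enantiotopic-group-selective methanolysis with a cinchona alkaloid.
2. The cyclobutane is the syn head-to-head [2+2] photodimer of the E-pyranonyl butenoic acid 14, with two molecules held on a naphthalene-1,8-diol template.
3. The pyranone of 14 comes from lactonisation of triketide 9. The key C–C bond (pyranone C5–C6) is made by intermolecular crossed Claisen acylation of the dianion of ethyl 2-methylacetoacetate (7) with Weinreb amide 6.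
4. Amide 6 comes from an E-selective Wittig reaction of glycolaldehyde with Ph3P=C(Me)CO2Et, which fixes the alkene geometry.
5. Ring order: pyranone (step 5), cyclobutane (step 11), transient anhydride ring (step 13, opened in step 14).

Assumption: the facial sense of the alkaloid-mediated methanolysis is carried over from simple cis-fused succinic anhydrides (quinine gives (1S,2R)-2-(methoxycarbonyl)cyclohex-4-ene-1-carboxylic acid from tetrahydrophthalic anhydride, quinidine its enantiomer), which makes quinidine the alkaloid for 20; this sense is recalled from precedent, not certain, and must be confirmed on the product before scale-up.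

**Route**

Step 1
Reactants: 1 1,4-dioxane-2,5-diol (glycolaldehyde dimer); 2 ethyl 2-(triphenyl-λ5-phosphanylidene)propanoate
Product: 4 ethyl (2E)-4-hydroxy-2-methylbut-2-enoate, via glycolaldehyde 3 (not isolated)
Conditions: 2 (2.1 equiv per 1), THF, 65 °C, 12 h
Reagents that add atoms: none
Why: the dimer cracks to aldehyde 3, which undergoes a Wittig olefination with the stabilised α-branched ylide to give the trisubstituted enoate with high E selectivity (ester trans to CH2OH), the geometry later copied into the ring.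

Step 2
Reactants: 4 ethyl (2E)-4-hydroxy-2-methylbut-2-enoate
Product: 5 ethyl (2E)-4-[(tert-butyldimethylsilyl)oxy]-2-methylbut-2-enoate
Conditions: TBSCl (1.1 equiv), imidazole (2.0 equiv), DMF, 0 °C → rt
Reagents that add atoms: tert-butyldimethylsilyl chloride, CC(C)(C)[Si](C)(C)Cl
Why: standard silyl ether protection of the primary allylic alcohol, which must be masked before the strongly basic dianion step.

Step 3
Reactants: 5 ethyl (2E)-4-[(tert-butyldimethylsilyl)oxy]-2-methylbut-2-enoate
Product: 6 (2E)-4-[(tert-butyldimethylsilyl)oxy]-N-methoxy-N,2-dimethylbut-2-enamide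
Conditions: MeNH(OMe)·HCl (1.5 equiv), i-PrMgCl (3.0 equiv), THF, −20 → 0 °C
Reagents that add atoms: N,O-dimethylhydroxylamine hydrochloride, CNOC.Cl
Why: direct Weinreb aminolysis of the ester by the magnesium amide formed in the flask; the α-methyl enoate is a poor Michael acceptor, so attack is at the carbonyl and the E-alkene is untouched.

Step 4
Reactants: 7 ethyl 2-methyl-3-oxobutanoate (ethyl 2-methylacetoacetate); 6 (2E)-4-[(tert-butyldimethylsilyl)oxy]-N-methoxy-N,2-dimethylbut-2-enamide
Product: 9 ethyl (6E)-8-[(tert-butyldimethylsilyl)oxy]-2,6-dimethyl-3,5-dioxooct-6-enoate, via dilithium dianion of ethyl 2-methylacetoacetate 8 (not isolated)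
Conditions: 7 (1.6 equiv), LDA (3.3 equiv), THF, −78 → 0 °C; then 6 (1.0 equiv), −78 → −20 °C; AcOH quench
Reagents that add atoms: none
Why: crossed Claisen-type acylation in which the terminal carbon of the dianion, its most nucleophilic site, adds to the Weinreb amide to give a chelated tetrahedral intermediate that releases the 1,3-diketone only on work-up, so there is no over-addition and no quenching of the nucleophile by product.

Step 5
Reactants: 9 ethyl (6E)-8-[(tert-butyldimethylsilyl)oxy]-2,6-dimethyl-3,5-dioxooct-6-enoate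
Product: 10 6-[(2E)-4-[(tert-butyldimethylsilyl)oxy]but-2-en-2-yl]-4-hydroxy-3-methyl-2H-pyran-2-one
Conditions: DBU (1.5 equiv), toluene, rt → 50 °C; cold 10% citric acid work-up
Reagents that add atoms: none
Why: base-mediated lactonisation of the 3,5-diketo ester (the C5 enol oxygen attacks the ethyl ester with loss of ethanol) gives the 4-hydroxy-2-pyranone as the thermodynamic sink; the silyl ether tolerates DBU.

Step 6
Reactants: 10 6-[(2E)-4-[(tert-butyldimethylsilyl)oxy]but-2-en-2-yl]-4-hydroxy-3-methyl-2H-pyran-2-one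
Product: 11 6-[(2E)-4-[(tert-butyldimethylsilyl)oxy]but-2-en-2-yl]-4-methoxy-3-methyl-2H-pyran-2-one
Conditions: Me2SO4 (1.3 equiv), K2CO3 (2 equiv), acetone, 40 °C
Reagents that add atoms: dimethyl sulfate, COS(=O)(=O)OC
Why: O-methylation of the vinylogous acid under K2CO3/acetone conditions favours the 4-methoxy-2-pyranone; the minor 2-methoxy-4-pyranone isomer is removed by chromatography.

Step 7
Reactants: 11 6-[(2E)-4-[(tert-butyldimethylsilyl)oxy]but-2-en-2-yl]-4-methoxy-3-methyl-2H-pyran-2-one
Product: 12 6-[(2E)-4-hydroxybut-2-en-2-yl]-4-methoxy-3-methyl-2H-pyran-2-one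
Conditions: TBAF (1.2 equiv), AcOH (1.2 equiv), THF, 0 °C → rt
Reagents that add atoms: none
Why: fluoride-mediated desilylation, buffered with acetic acid so that the base-sensitive pyranone is not exposed to free alkoxide or hydroxide.

Step 8
Reactants: 12 6-[(2E)-4-hydroxybut-2-en-2-yl]-4-methoxy-3-methyl-2H-pyran-2-one
Product: 13 (2E)-3-(4-methoxy-3-methyl-2-oxo-2H-pyran-6-yl)but-2-enal
Conditions: activated MnO2 (15 equiv), CH2Cl2, rt, dark
Reagents that add atoms: none
Why: chemoselective allylic oxidation with MnO2 under neutral conditions stops at the enal and does not isomerise the E-alkene.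

Step 9
Reactants: 13 (2E)-3-(4-methoxy-3-methyl-2-oxo-2H-pyran-6-yl)but-2-enal
Product: 14 (2E)-3-(4-methoxy-3-methyl-2-oxo-2H-pyran-6-yl)but-2-enoic acid
Conditions: NaClO2 (3 equiv), NaH2PO4 (3 equiv), 2-methyl-2-butene (10 equiv), t-BuOH/H2O 3:1, 0 °C → rt, dark
Reagents that add atoms: sodium chlorite, [Na+].[O-]Cl=O
Why: Pinnick oxidation converts the enal to the acid at pH about 4 without touching the pyranone or the alkene, the scavenger removing HOCl.

Step 10
Reactants: 14 (2E)-3-(4-methoxy-3-methyl-2-oxo-2H-pyran-6-yl)but-2-enoic acid; 15 naphthalene-1,8-diol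
Product: 16 naphthalene-1,8-diyl bis[(2E)-3-(4-methoxy-3-methyl-2-oxo-2H-pyran-6-yl)but-2-enoate]
Conditions: 14 (2.1 equiv), 15 (1.0 equiv), DCC (2.4 equiv), DMAP (0.2 equiv), CH2Cl2, 0 °C → rt, N2, dark
Reagents that add atoms: none
Why: Steglich esterification of both peri hydroxyls attaches two monomers to the rigid template that will pre-organise them for the cycloaddition.

Step 11
Reactants: 16 naphthalene-1,8-diyl bis[(2E)-3-(4-methoxy-3-methyl-2-oxo-2H-pyran-6-yl)but-2-enoate]
Product: 17 naphthalene-1,8-diyl (1R,2S,3R,4S)-3,4-bis(4-methoxy-3-methyl-2-oxo-2H-pyran-6-yl)-3,4-dimethylcyclobutane-1,2-dicarboxylate (cyclic meso diester; ester groups cis; pyranones cis; each pyranone trans to the adjacent ester)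
Conditions: hν (365 nm LED), crystalline solid as a thin layer, rt, N2, 24–48 h
Reagents that add atoms: none
Why: the peri oxygens hold the two enoate arms parallel, head-to-head and about 3.5–4 Å apart, so a suprafacial template-directed [2+2] photocycloaddition in the solid gives the syn head-to-head dimer with E geometry retained, which sets all four stereocentres in the meso relative configuration.

Step 12
Reactants: 17 naphthalene-1,8-diyl (1R,2S,3R,4S)-3,4-bis(4-methoxy-3-methyl-2-oxo-2H-pyran-6-yl)-3,4-dimethylcyclobutane-1,2-dicarboxylate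
Product: 18 (1R,2S,3R,4S)-3,4-bis(4-methoxy-3-methyl-2-oxo-2H-pyran-6-yl)-3,4-dimethylcyclobutane-1,2-dicarboxylic acid (meso)
Conditions: LiOH·H2O (4 equiv), THF/H2O 3:1, 0 °C, 1–2 h; then 1 M HCl to pH 2
Reagents that add atoms: lithium hydroxide, [Li+].[OH-]
Why: saponification of the aryl esters, which are far more electrophilic than the pyranone lactones (the second falls by neighbouring-carboxylate participation), is fast enough at 0 °C to avoid epimerising the α-CH centres, and the template is recovered.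

Step 13
Reactants: 18 (1R,2S,3R,4S)-3,4-bis(4-methoxy-3-methyl-2-oxo-2H-pyran-6-yl)-3,4-dimethylcyclobutane-1,2-dicarboxylic acid
Product: 19 (1R,5S,6R,7S)-6,7-bis(4-methoxy-3-methyl-2-oxo-2H-pyran-6-yl)-6,7-dimethyl-3-oxabicyclo[3.2.0]heptane-2,4-dione (meso; methyls on the face of the anhydride ring; pyranones on the face of the bridgehead hydrogens)
Conditions: Ac2O, 80 °C, 2 h; evaporate with toluene
Reagents that add atoms: none
Why: dehydrative cyclisation of the cis-1,2-diacid to the five-membered cyclic anhydride, which only the cis acid can form and which touches no stereocentre.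

Step 14
Reactants: 19 (1R,5S,6R,7S)-6,7-bis(4-methoxy-3-methyl-2-oxo-2H-pyran-6-yl)-6,7-dimethyl-3-oxabicyclo[3.2.0]heptane-2,4-dione
Product: 20 (1S,2R,3S,4R)-2-(methoxycarbonyl)-3,4-bis(4-methoxy-3-methyl-2-oxo-2H-pyran-6-yl)-3,4-dimethylcyclobutane-1-carboxylic acid
Conditions: quinidine (1.1 equiv), MeOH (3.0 equiv), toluene, −55 °C, 72–96 h; 1 M HCl work-up; recrystallise to raise ee
Reagents that add atoms: methanol, CO
Why: cinchona-alkaloid desymmetrisation of the meso anhydride, in which quinidine as a chiral general base delivers methanol to one enantiotopic carbonyl (the one on the carbon that becomes C2), turning the meso framework into the single (1S,2R,3S,4R) enantiomer.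

**Compound list**
1 | 1,4-dioxane-2,5-diol (glycolaldehyde dimer) | OC1COC(O)CO1 | starting material
2 | ethyl 2-(triphenyl-λ5-phosphanylidene)propanoate | CCOC(=O)C(C)=P(c1ccccc1)(c1ccccc1)c1ccccc1 | starting material
3 | glycolaldehyde | OCC=O | intermediate
4 | ethyl (2E)-4-hydroxy-2-methylbut-2-enoate | CCOC(=O)/C(C)=C/CO | intermediate
5 | ethyl (2E)-4-[(tert-butyldimethylsilyl)oxy]-2-methylbut-2-enoate | CCOC(=O)/C(C)=C/CO[Si](C)(C)C(C)(C)C | intermediate
6 | (2E)-4-[(tert-butyldimethylsilyl)oxy]-N-methoxy-N,2-dimethylbut-2-enamide | CON(C)C(=O)/C(C)=C/CO[Si](C)(C)C(C)(C)C | intermediate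
7 | ethyl 2-methyl-3-oxobutanoate (ethyl 2-methylacetoacetate) | CCOC(=O)C(C)C(C)=O | starting material
8 | dilithium dianion (dienolate) of ethyl 2-methylacetoacetate | [Li+].[Li+].C=C([O-])C(C)=C([O-])OCC | intermediate
9 | ethyl (6E)-8-[(tert-butyldimethylsilyl)oxy]-2,6-dimethyl-3,5-dioxooct-6-enoate | CCOC(=O)C(C)C(=O)CC(=O)/C(C)=C/CO[Si](C)(C)C(C)(C)C | intermediate
10 | 6-[(2E)-4-[(tert-butyldimethylsilyl)oxy]but-2-en-2-yl]-4-hydroxy-3-methyl-2H-pyran-2-one | Cc1c(O)cc(/C(C)=C/CO[Si](C)(C)C(C)(C)C)oc1=O | intermediate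
11 | 6-[(2E)-4-[(tert-butyldimethylsilyl)oxy]but-2-en-2-yl]-4-methoxy-3-methyl-2H-pyran-2-one | COc1cc(/C(C)=C/CO[Si](C)(C)C(C)(C)C)oc(=O)c1C | intermediate
12 | 6-[(2E)-4-hydroxybut-2-en-2-yl]-4-methoxy-3-methyl-2H-pyran-2-one | COc1cc(/C(C)=C/CO)oc(=O)c1C | intermediate
13 | (2E)-3-(4-methoxy-3-methyl-2-oxo-2H-pyran-6-yl)but-2-enal | COc1cc(/C(C)=C/C=O)oc(=O)c1C | intermediate
14 | (2E)-3-(4-methoxy-3-methyl-2-oxo-2H-pyran-6-yl)but-2-enoic acid | COc1cc(/C(C)=C/C(=O)O)oc(=O)c1C | intermediate
15 | naphthalene-1,8-diol | Oc1cccc2cccc(O)c12 | starting material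
16 | naphthalene-1,8-diyl bis[(2E)-3-(4-methoxy-3-methyl-2-oxo-2H-pyran-6-yl)but-2-enoate] | COc1cc(/C(C)=C/C(=O)Oc2cccc3cccc(OC(=O)/C=C(\C)c4cc(OC)c(C)c(=O)o4)c23)oc(=O)c1C | intermediate
17 | naphthalene-1,8-diyl (1R,2S,3R,4S)-3,4-bis(4-methoxy-3-methyl-2-oxo-2H-pyran-6-yl)-3,4-dimethylcyclobutane-1,2-dicarboxylate (cyclic meso diester) | O=C1Oc2cccc3cccc(OC(=O)[C@@H]4[C@H]1[C@@](C)(c5cc(OC)c(C)c(=O)o5)[C@@]4(C)c5cc(OC)c(C)c(=O)o5)c23 | intermediate
18 | (1R,2S,3R,4S)-3,4-bis(4-methoxy-3-methyl-2-oxo-2H-pyran-6-yl)-3,4-dimethylcyclobutane-1,2-dicarboxylic acid (meso) | OC(=O)[C@@H]1[C@H](C(=O)O)[C@@](C)(c2cc(OC)c(C)c(=O)o2)[C@@]1(C)c1cc(OC)c(C)c(=O)o1 | intermediate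
19 | (1R,5S,6R,7S)-6,7-bis(4-methoxy-3-methyl-2-oxo-2H-pyran-6-yl)-6,7-dimethyl-3-oxabicyclo[3.2.0]heptane-2,4-dione (meso) | O=C1OC(=O)[C@@H]2[C@H]1[C@@](C)(c3cc(OC)c(C)c(=O)o3)[C@@]2(C)c1cc(OC)c(C)c(=O)o1 | intermediate
20 | (1S,2R,3S,4R)-2-(methoxycarbonyl)-3,4-bis(4-methoxy-3-methyl-2-oxo-2H-pyran-6-yl)-3,4-dimethylcyclobutane-1-carboxylic acid | COC(=O)[C@@H]1[C@H](C(=O)O)[C@@](C)(c2cc(OC)c(C)c(=O)o2)[C@@]1(C)c1cc(OC)c(C)c(=O)o1 | target

**Totals and risks**

Total step count: 14. Longest linear sequence: 14 steps (1 → 20; 2, 7 and 15 enter as commercial materials).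

Steps most likely to fail:

Step 11 (photodimerisation). The template precedent is for cinnamates; here each alkene is trisubstituted and carries a pyranone, two adjacent quaternary centres must form, and the pyranone has its own photochemistry. The fallback sets out from acid 14 and comes back at diacid 18, so it bypasses 16 and 17. Acid 14 is crystallised with half an equivalent of ethane-1,2-diamine from ethanol to give the double salt ethane-1,2-diaminium bis[(2E)-3-(4-methoxy-3-methyl-2-oxo-2H-pyran-6-yl)but-2-enoate] F1, in which the gauche diammonium ion bridges two carboxylates head-to-head. Irradiating the crystals at 365 nm gives ethane-1,2-diaminium (1R,2S,3R,4S)-3,4-bis(4-methoxy-3-methyl-2-oxo-2H-pyran-6-yl)-3,4-dimethylcyclobutane-1,2-dicarboxylate F2, and acidification with 1 M HCl releases 18. This replaces the covalent template with an ionic crystal-engineering template and needs no ester cleavage.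

Step 14 (desymmetrisation). The anhydride is flanked by two quaternary carbons, so rate and ee may be poor, and the facial sense rests on the assumption stated above. The fallback sets out from anhydride 19 and comes back at 20. Anhydride 19 is opened without selectivity (MeOH, Et3N, cat. DMAP, CH2Cl2, rt, then acid) to the racemic hemiester, that is 20 together with its enantiomer (1R,2S,3R,4S)-2-(methoxycarbonyl)-3,4-bis(4-methoxy-3-methyl-2-oxo-2H-pyran-6-yl)-3,4-dimethylcyclobutane-1-carboxylic acid F3. The racemate is resolved by fractional crystallisation with (R)-1-phenylethylamine, which gives the two diastereomeric salts (R)-1-phenylethanaminium (1S,2R,3S,4R)-2-(methoxycarbonyl)-3,4-bis(4-methoxy-3-methyl-2-oxo-2H-pyran-6-yl)-3,4-dimethylcyclobutane-1-carboxylate F4 and (R)-1-phenylethanaminium (1R,2S,3R,4S)-2-(methoxycarbonyl)-3,4-bis(4-methoxy-3-methyl-2-oxo-2H-pyran-6-yl)-3,4-dimethylcyclobutane-1-carboxylate F5. If F5 is the less soluble salt, the S-amine is used instead. An X-ray structure of the crystalline salt, with the amine as internal reference, proves the absolute configuration independently of any alkaloid model, and acidifying F4 gives 20.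

Step 4 (Claisen acylation). The dianion is α-branched and the amide carbonyl is hindered by its α-methyl group, so acylation may be slow or low-yielding. The fallback sets out from Weinreb amide 6 and comes back at triketide 9, replacing the acylation by an aldol addition followed by oxidation. Amide 6 is reduced with DIBAL-H (THF, −78 °C) to (2E)-4-[(tert-butyldimethylsilyl)oxy]-2-methylbut-2-enal F6. Dianion 8, made from 7 as before, adds 1,2 to this aldehyde at −78 °C to give ethyl (6E)-8-[(tert-butyldimethylsilyl)oxy]-5-hydroxy-2,6-dimethyl-3-oxooct-6-enoate F7 as a diastereomer mixture. Dess–Martin periodinane (CH2Cl2, NaHCO3, rt) then oxidises the allylic alcohol to 9.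

**Further compounds**
F1 | step 11 | ethane-1,2-diaminium bis[(2E)-3-(4-methoxy-3-methyl-2-oxo-2H-pyran-6-yl)but-2-enoate] | [NH3+]CC[NH3+].COc1cc(/C(C)=C/C(=O)[O-])oc(=O)c1C.COc1cc(/C(C)=C/C(=O)[O-])oc(=O)c1C
F2 | step 11 | ethane-1,2-diaminium (1R,2S,3R,4S)-3,4-bis(4-methoxy-3-methyl-2-oxo-2H-pyran-6-yl)-3,4-dimethylcyclobutane-1,2-dicarboxylate | [NH3+]CC[NH3+].[O-]C(=O)[C@@H]1[C@H](C(=O)[O-])[C@@](C)(c2cc(OC)c(C)c(=O)o2)[C@@]1(C)c1cc(OC)c(C)c(=O)o1
F3 | step 14 | (1R,2S,3R,4S)-2-(methoxycarbonyl)-3,4-bis(4-methoxy-3-methyl-2-oxo-2H-pyran-6-yl)-3,4-dimethylcyclobutane-1-carboxylic acid | COC(=O)[C@H]1[C@@H](C(=O)O)[C@](C)(c2cc(OC)c(C)c(=O)o2)[C@]1(C)c1cc(OC)c(C)c(=O)o1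
F4 | step 14 | (R)-1-phenylethanaminium (1S,2R,3S,4R)-2-(methoxycarbonyl)-3,4-bis(4-methoxy-3-methyl-2-oxo-2H-pyran-6-yl)-3,4-dimethylcyclobutane-1-carboxylate | C[C@@H]([NH3+])c1ccccc1.COC(=O)[C@@H]1[C@H](C(=O)[O-])[C@@](C)(c2cc(OC)c(C)c(=O)o2)[C@@]1(C)c1cc(OC)c(C)c(=O)o1
F5 | step 14 | (R)-1-phenylethanaminium (1R,2S,3R,4S)-2-(methoxycarbonyl)-3,4-bis(4-methoxy-3-methyl-2-oxo-2H-pyran-6-yl)-3,4-dimethylcyclobutane-1-carboxylate | C[C@@H]([NH3+])c1ccccc1.COC(=O)[C@H]1[C@@H](C(=O)[O-])[C@](C)(c2cc(OC)c(C)c(=O)o2)[C@]1(C)c1cc(OC)c(C)c(=O)o1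
F6 | step 4 | (2E)-4-[(tert-butyldimethylsilyl)oxy]-2-methylbut-2-enal | O=C/C(C)=C/CO[Si](C)(C)C(C)(C)C
F7 | step 4 | ethyl (6E)-8-[(tert-butyldimethylsilyl)oxy]-5-hydroxy-2,6-dimethyl-3-oxooct-6-enoate | CCOC(=O)C(C)C(=O)CC(O)/C(C)=C/CO[Si](C)(C)C(C)(C)C
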